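**Plan**

Numbering of the target: 6-oxabicyclo[3.2.2]non-3-ene-2,7-dione. C1 is the H-bridgehead, C2 the ketone, C3 carries allyl, C4 is the vinyl CH, C5 is the ketal carbon, O6, C7 is the lactone C=O, C8 carries aryl, C9 carries methyl.
Retrosynthesis: (a) take out O6 (Baeyer-Villiger) to reach a bicyclo[3.2.1]oct-3-ene-2,8-dione; (b) cut C4-C5 by returning the vinyl CH to the carbonyl carbon (retro-semipinacol), which gives a cis-bicyclo[3.3.0]octadienol; (c) cut that vinyl-carbinol bond (vinyllithium plus ketone) and C1-C2 (aldol) to reach a 2-methoxycyclopentenone and a Z iodo enal; (d) open the cyclopentenone by a retro-Nazarov step.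
Enabling feature: without O6, C5 (OMe) and C7 (C=O) are vicinal, and C5 also holds vinyl C4. This is the product pattern of a 1,2-vinyl shift from a carbinol carbon onto a neighbouring methoxy-oxocarbenium carbon, so the bridged six- and seven-membered rings can grow out of an easily closed five-membered ring.
Forward order of rings: ring B (C1, C8, C9, C5, C7) by Nazarov cyclisation; ring A (five-membered) by aldol and vinyllithium closure; ring A expands to the cyclohexenone, closing C4-C5; oxygen insertion turns ring B into the delta-lactone.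
Stereochemistry: C8 comes from the chiral acid in the Nazarov step and C1 from an aldol anti to aryl. C5 comes from the suprafacial shift on the face fixed by the cis ring fusion, and C9 from reversible protonation that settles trans to aryl. The Baeyer-Villiger migration retains C5.

Key step: step 10

Assumption: one enantiomer of the acid in step 5 is taken to give the 4R ketone by analogy with cyclic alpha-alkoxy dienones; both are equally available, and the sense of induction is to be established on the first run.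

**Route**

Step 1
Reactants: 1 pentan-3-one
Product: 2 3,3-dimethoxypentan-2-ol (racemic)
Conditions: PhI(OAc)2, KOH, MeOH, 0 °C to rt
Reagents that add atoms: methanol, CO
Why: The Moriarty oxidation (enolate attack on trivalent iodine, methoxide addition, closure to a methoxy epoxide and its opening by methoxide) turns an enolisable ketone into the alpha-hydroxy dimethyl ketal, the symmetry of 1 leaves no regiochemical choice, and the racemic carbinol centre is erased in step 2.

Step 2
Reactants: 2 3,3-dimethoxypentan-2-ol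
Product: 3 3,3-dimethoxypentan-2-one
Conditions: (n-Pr)4N[RuO4] (5 mol %), N-methylmorpholine N-oxide, 4 Å MS, CH2Cl2, rt
Reagents that add atoms: none
Why: A Ley-Griffith oxidation is neutral enough to leave the acid-labile ketal untouched while the secondary alcohol becomes the methyl ketone.

Step 3
Reactants: 3 3,3-dimethoxypentan-2-one
Product: 4 (Z)-3-methoxypent-3-en-2-one
Conditions: p-TsOH (1 mol %), neat, 140 °C, MeOH distilled off
Reagents that add atoms: none
Why: Acid-catalysed 1,2-elimination of methanol from an alpha-keto ketal, driven by removal of the methanol, can only run towards C4 and should give the Z enol ether with the methyl group trans to the acetyl group.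

Step 4
Reactants: 4 (Z)-3-methoxypent-3-en-2-one; 5 3,4,5-trimethoxybenzaldehyde
Product: 6 (1E,4Z)-4-methoxy-1-(3,4,5-trimethoxyphenyl)hexa-1,4-dien-3-one
Conditions: NaOH (0.3 equiv), MeOH, 0 °C to rt
Reagents that add atoms: none
Why: In this Claisen-Schmidt aldol condensation the acetyl methyl group is the only alpha position of 4 that can enolise and 5 cannot enolise, so E1cB dehydration should give the E styryl ketone alone.

Step 5
Reactants: 6 (1E,4Z)-4-methoxy-1-(3,4,5-trimethoxyphenyl)hexa-1,4-dien-3-one
Product: 7 (4R)-2-methoxy-3-methyl-4-(3,4,5-trimethoxyphenyl)cyclopent-2-en-1-one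
Conditions: 3,3'-di(9-phenanthryl)-1,1'-binaphthalene-2,2'-diyl N-(trifluoromethylsulfonyl)phosphoramidate (5 mol %, enantiomer as required for the 4R ketone), CHCl3, 0 °C
Reagents that add atoms: none
Why: In this Brønsted-acid-catalysed asymmetric Nazarov cyclisation the protonated dienone closes by conrotatory 4π electrocyclisation inside the chiral ion pair, which sets C4, and the methoxy group localises the charge so that proton loss gives the enol-ether double bond and not the aryl-conjugated one.

Step 6
Reactants: 8 prop-2-yn-1-ol; 9 allylmagnesium bromide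
Product: 11 (Z)-2-(iodomethylidene)pent-4-en-1-ol, via cyclic vinylmagnesium alkoxide 10 (not isolated)
Conditions: 9 (2.5 equiv), CuI (10 mol %), Et2O, 0 °C to rt; then I2, THF, −40 to 0 °C; aqueous work-up
Reagents that add atoms: iodine, II
Why: Copper-catalysed carbomagnesiation of the propargylic alkoxide places the allyl group on the inner alkyne carbon and magnesium on the terminus within a five-membered chelate, and iodinolysis with retention fixes iodine cis to the hydroxymethyl group (Z).

Step 7
Reactants: 11 (Z)-2-(iodomethylidene)pent-4-en-1-ol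
Product: 12 (Z)-2-(iodomethylidene)pent-4-enal
Conditions: MnO2, CH2Cl2, rt, dark
Reagents that add atoms: none
Why: Allylic alcohol oxidation with MnO2 is neutral and stops at the aldehyde, and exclusion of light guards the Z geometry.

Step 8
Reactants: 7 (4R)-2-methoxy-3-methyl-4-(3,4,5-trimethoxyphenyl)cyclopent-2-en-1-one; 12 (Z)-2-(iodomethylidene)pent-4-enal
Product: 15 (4R,5R)-5-[(2Z)-2-(iodomethylidene)-1-(triethylsilyloxy)pent-4-en-1-yl]-2-methoxy-3-methyl-4-(3,4,5-trimethoxyphenyl)cyclopent-2-en-1-one (both carbinol epimers), via lithium enolate 13 (not isolated), via lithium aldolate 14 (not isolated)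
Conditions: LDA, THF, −78 °C; 12, −78 °C; then Et3SiOTf, −78 °C
Reagents that add atoms: triethylsilyl trifluoromethanesulfonate, CC[Si](CC)(CC)OS(=O)(=O)C(F)(F)F
Why: Kinetic alpha'-deprotonation and 1,2-selective aldol addition bring the aldehyde in anti to the neighbouring aryl group, which sets C5 trans, the carbinol centre is of no consequence because step 11 erases it, and silylation in the cold blocks retro-aldol cleavage.

Step 9
Reactants: 15 (4R,5R)-5-[(2Z)-2-(iodomethylidene)-1-(triethylsilyloxy)pent-4-en-1-yl]-2-methoxy-3-methyl-4-(3,4,5-trimethoxyphenyl)cyclopent-2-en-1-one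
Product: 18 (3aR,6R,6aR)-4-methoxy-5-methyl-2-(prop-2-en-1-yl)-1-(triethylsilyloxy)-6-(3,4,5-trimethoxyphenyl)-6,6a-dihydropentalen-3a(1H)-ol (cis-fused; 3a-OH, 6a-H and 6-aryl on one face), via vinyllithium 16 (not isolated), via lithium alkoxide 17 (not isolated)
Conditions: t-BuLi (2.1 equiv), Et2O, −78 °C; then H2O
Reagents that add atoms: none
Why: Iodine-lithium exchange outruns attack of t-BuLi on the carbonyl group, and the Z vinyllithium, held on the face anti to aryl, adds 1,2 to the ketone in a 5-exo-trig intramolecular carbonyl addition that can only give the cis-fused carbinol, which sets C3a.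

Step 10
Reactants: 18 (3aR,6R,6aR)-4-methoxy-5-methyl-2-(prop-2-en-1-yl)-1-(triethylsilyloxy)-6-(3,4,5-trimethoxyphenyl)-6,6a-dihydropentalen-3a(1H)-ol
Product: 21 (1R,5R,6R,7R)-2-hydroxy-5-methoxy-6-methyl-3-(prop-2-en-1-yl)-7-(3,4,5-trimethoxyphenyl)bicyclo[3.2.1]oct-3-en-8-one (both C2 epimers; aryl exo, methyl endo), via oxocarbenium ion 19 (not isolated), via silyl ether 20 (not isolated)
Conditions: 10-camphorsulfonic acid (0.2 equiv), 4 Å MS, CH2Cl2, −20 °C to rt; then MeOH, rt
Reagents that add atoms: none
Why: The acid protonates the enol ether of 18 at C5 (pentalene numbering) to give methoxy-oxocarbenium ion 19, vinyl carbon C3 then migrates from the carbinol carbon C3a to the cationic C4 while the hydroxyl group becomes the C8 ketone of 20, and the methanol added at the end only removes the triethylsilyl group. The closest known reaction type is the oxonium-ion-initiated pinacol-type (semipinacol) ring expansion of carbinols made from alpha-metalated enol ethers and cycloalkanones. The shift closes the six-membered enone ring (C1 to C5 plus C8) and with it the seven-membered carbocycle (C1 to C7) by a suprafacial 1,2-migration through a three-centre, cyclopropylcarbinyl-like transition state at the cost of five-membered ring A, so a fused bicyclo[3.3.0] skeleton becomes a bridged bicyclo[3.2.1] skeleton. C5 of 20 is fixed because the migrating carbon stays on the face where the cis ring fusion holds it, which puts methoxy anti to the new bond, and C6 arises in a reversible protonation, so the product should derive from the epimer of 19 with methyl trans to aryl, the one that avoids eclipsed vicinal groups on the developing two-carbon bridge. The step needs protonation of the enol ether rather than ionisation of the doubly allylic alcohol, secured by a weak acid in a dry non-polar medium in the cold and by methoxy sitting on the central, non-stabilising carbon of the allyl cation that ionisation would give, and it needs migration of C3 rather than C6a, secured because the latter would contract ring B to a cyclobutane. Exchange of an enol ether and an alcohol for a ketone and an ether pays for the added strain.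

Step 11
Reactants: 21 (1R,5R,6R,7R)-2-hydroxy-5-methoxy-6-methyl-3-(prop-2-en-1-yl)-7-(3,4,5-trimethoxyphenyl)bicyclo[3.2.1]oct-3-en-8-one
Product: 22 (1R,5R,6R,7R)-5-methoxy-6-methyl-3-(prop-2-en-1-yl)-7-(3,4,5-trimethoxyphenyl)bicyclo[3.2.1]oct-3-ene-2,8-dione
Conditions: Dess-Martin periodinane, CH2Cl2, rt
Reagents that add atoms: none
Why: Dess-Martin oxidation of the secondary allylic alcohol merges both C2 epimers into one enone, and the 1,3-dione cannot enolise at the bridgehead, so C1 is safe.

Step 12
Reactants: 22 (1R,5R,6R,7R)-5-methoxy-6-methyl-3-(prop-2-en-1-yl)-7-(3,4,5-trimethoxyphenyl)bicyclo[3.2.1]oct-3-ene-2,8-dione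
Product: 23 (1R,5S,8R,9R)-5-methoxy-9-methyl-3-(prop-2-en-1-yl)-8-(3,4,5-trimethoxyphenyl)-6-oxabicyclo[3.2.2]non-3-ene-2,7-dione (target)
Conditions: mCPBA (1.1 equiv), CH2Cl2, 0 °C
Reagents that add atoms: 3-chloroperoxybenzoic acid, O=C(OO)c1cccc(Cl)c1
Why: In this Baeyer-Villiger oxidation the strained one-carbon-bridge ketone takes up the peracid far faster than the enone carbonyl, the methoxy-bearing bridgehead migrates with retention because its oxygen stabilises the developing charge while the other bridgehead is deactivated by the C2 ketone, and the monosubstituted alkene and the enone are poor partners for the peracid.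

**Compound list**

1 | pentan-3-one | CCC(=O)CC | starting material
2 | 3,3-dimethoxypentan-2-ol (racemic) | CCC(OC)(OC)C(C)O | intermediate
3 | 3,3-dimethoxypentan-2-one | CCC(OC)(OC)C(C)=O | intermediate
4 | (Z)-3-methoxypent-3-en-2-one | C/C=C(\OC)C(C)=O | intermediate
5 | 3,4,5-trimethoxybenzaldehyde | COc1cc(C=O)cc(OC)c1OC | starting material
6 | (1E,4Z)-4-methoxy-1-(3,4,5-trimethoxyphenyl)hexa-1,4-dien-3-one | C/C=C(\OC)C(=O)/C=C/c1cc(OC)c(OC)c(OC)c1 | intermediate
7 | (4R)-2-methoxy-3-methyl-4-(3,4,5-trimethoxyphenyl)cyclopent-2-en-1-one | O=C1C[C@H](c2cc(OC)c(OC)c(OC)c2)C(C)=C1OC | intermediate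
8 | prop-2-yn-1-ol | C#CCO | starting material
9 | allylmagnesium bromide | C=CC[Mg]Br | starting material
10 | cyclic vinylmagnesium alkoxide (4-allyl-2,5-dihydro-1,2-oxamagnesole) | C=CCC1=C[Mg]OC1 | intermediate
11 | (Z)-2-(iodomethylidene)pent-4-en-1-ol | OC/C(CC=C)=C\I | intermediate
12 | (Z)-2-(iodomethylidene)pent-4-enal | O=C/C(CC=C)=C\I | intermediate
13 | lithium enolate of 7 | [Li]OC1=C[C@H](c2cc(OC)c(OC)c(OC)c2)C(C)=C1OC | intermediate
14 | lithium aldolate | O=C1[C@@H](C(O[Li])/C(CC=C)=C\I)[C@H](c2cc(OC)c(OC)c(OC)c2)C(C)=C1OC | intermediate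
15 | (4R,5R)-keto vinyl iodide, triethylsilyl ether | O=C1[C@@H](C(O[Si](CC)(CC)CC)/C(CC=C)=C\I)[C@H](c2cc(OC)c(OC)c(OC)c2)C(C)=C1OC | intermediate
16 | vinyllithium from 15 | O=C1[C@@H](C(O[Si](CC)(CC)CC)/C(CC=C)=C\[Li])[C@H](c2cc(OC)c(OC)c(OC)c2)C(C)=C1OC | intermediate
17 | lithium alkoxide of 18 | [Li]O[C@]12C=C(CC=C)C(O[Si](CC)(CC)CC)[C@H]1[C@H](c1cc(OC)c(OC)c(OC)c1)C(C)=C2OC | intermediate
18 | (3aR,6R,6aR)-cis-fused dihydropentalen-3a-ol | O[C@]12C=C(CC=C)C(O[Si](CC)(CC)CC)[C@H]1[C@H](c1cc(OC)c(OC)c(OC)c1)C(C)=C2OC | intermediate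
19 | methoxy-oxocarbenium ion (methyl trans to aryl) | O[C@]12C=C(CC=C)C(O[Si](CC)(CC)CC)[C@H]1[C@H](c1cc(OC)c(OC)c(OC)c1)[C@@H](C)C2=[O+]C | intermediate
20 | (1R,5R,6R,7R)-5-methoxy-6-methyl-3-(prop-2-en-1-yl)-2-(triethylsilyloxy)-7-(3,4,5-trimethoxyphenyl)bicyclo[3.2.1]oct-3-en-8-one | C=CCC1=C[C@@]2(OC)C(=O)[C@@H](C1O[Si](CC)(CC)CC)[C@H](c1cc(OC)c(OC)c(OC)c1)[C@H]2C | intermediate
21 | (1R,5R,6R,7R)-2-hydroxy-5-methoxy-6-methyl-3-(prop-2-en-1-yl)-7-(3,4,5-trimethoxyphenyl)bicyclo[3.2.1]oct-3-en-8-one | C=CCC1=C[C@@]2(OC)C(=O)[C@@H](C1O)[C@H](c1cc(OC)c(OC)c(OC)c1)[C@H]2C | intermediate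
22 | (1R,5R,6R,7R)-5-methoxy-6-methyl-3-(prop-2-en-1-yl)-7-(3,4,5-trimethoxyphenyl)bicyclo[3.2.1]oct-3-ene-2,8-dione | C=CCC1=C[C@@]2(OC)C(=O)[C@@H](C1=O)[C@H](c1cc(OC)c(OC)c(OC)c1)[C@H]2C | intermediate
23 | (1R,5S,8R,9R)-5-methoxy-9-methyl-3-(prop-2-en-1-yl)-8-(3,4,5-trimethoxyphenyl)-6-oxabicyclo[3.2.2]non-3-ene-2,7-dione | C=CCC1=C[C@@]2(OC)OC(=O)[C@@H](C1=O)[C@H](c1cc(OC)c(OC)c(OC)c1)[C@H]2C | target

**Step count and risks**

Total step count: 12. Longest linear sequence: 10 (steps 1 to 5 and 8 to 12).

Steps most likely to fail: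

1. Step 10. Acid-induced ionisation of the doubly allylic tertiary alcohol may outrun the shift, or the protonation may end with methyl cis to aryl. The fallback runs from 18 back to 20.
   - The enol ether is hydrolysed on oxalic-acid-doped wet silica gel to the fused alpha-ketol (3aR,5R,6S,6aR)-3a-hydroxy-5-methyl-2-(prop-2-en-1-yl)-1-(triethylsilyloxy)-6-(3,4,5-trimethoxyphenyl)-3a,5,6,6a-tetrahydropentalen-4(1H)-one F1, in which C5 can equilibrate to the trans epimer.
   - An acyloin (alpha-ketol) rearrangement with Al(O-t-Bu)3 in toluene moves the same vinyl carbon and gives the bridgehead ketol (1R,5R,6R,7R)-5-hydroxy-6-methyl-3-(prop-2-en-1-yl)-2-(triethylsilyloxy)-7-(3,4,5-trimethoxyphenyl)bicyclo[3.2.1]oct-3-en-8-one F2.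
   - O-methylation with MeOTf and 2,6-di-tert-butyl-4-methylpyridine gives 20, which is desilylated as in step 10.

2. Step 5. Turnover may be slow or torquoselectivity poor, because the dienone has no alpha substituent on the styryl arm and carries an electron-rich aryl group. The fallback runs from 3 and 5 back to 7.
   - 3 is carbomethoxylated (NaH, dimethyl carbonate) to methyl 4,4-dimethoxy-3-oxohexanoate F3.
   - Knoevenagel condensation with 5 (piperidine, AcOH) gives methyl 2-(2,2-dimethoxybutanoyl)-3-(3,4,5-trimethoxyphenyl)prop-2-enoate F4.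
   - Me3SiOTf and i-Pr2NEt remove methanol to give methyl 2-[(Z)-2-methoxybut-2-enoyl]-3-(3,4,5-trimethoxyphenyl)prop-2-enoate F5.
   - A polarised Nazarov cyclisation with Cu(SbF6)2 and (S,S)-t-Bu-bis(oxazoline), which binds the 1,3-dicarbonyl unit as a chelate, gives methyl (1S,5R)-3-methoxy-4-methyl-2-oxo-5-(3,4,5-trimethoxyphenyl)cyclopent-3-ene-1-carboxylate F6.
   - Krapcho demethoxycarbonylation (LiCl, wet DMSO, 130 °C) returns 7.

3. Step 12. Epoxidation of the terminal alkene may compete with oxygen insertion. The fallback runs from 22 back to 23.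
   - Excess mCPBA drives both events to the epoxy lactone (1R,5S,8R,9R)-5-methoxy-9-methyl-3-(oxiran-2-ylmethyl)-8-(3,4,5-trimethoxyphenyl)-6-oxabicyclo[3.2.2]non-3-ene-2,7-dione F7.
   - The terminal epoxide is then deoxygenated by oxygen transfer to PPh3 with CH3ReO3 as catalyst in benzene, which restores the allyl group of 23.

**Further compounds**

F1 | step 10 | (3aR,5R,6S,6aR)-3a-hydroxy-5-methyl-2-(prop-2-en-1-yl)-1-(triethylsilyloxy)-6-(3,4,5-trimethoxyphenyl)-3a,5,6,6a-tetrahydropentalen-4(1H)-one | O[C@]12C=C(CC=C)C(O[Si](CC)(CC)CC)[C@H]1[C@H](c1cc(OC)c(OC)c(OC)c1)[C@@H](C)C2=O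
F2 | step 10 | (1R,5R,6R,7R)-5-hydroxy-6-methyl-3-(prop-2-en-1-yl)-2-(triethylsilyloxy)-7-(3,4,5-trimethoxyphenyl)bicyclo[3.2.1]oct-3-en-8-one | C=CCC1=C[C@@]2(O)C(=O)[C@@H](C1O[Si](CC)(CC)CC)[C@H](c1cc(OC)c(OC)c(OC)c1)[C@H]2C
F3 | step 5 | methyl 4,4-dimethoxy-3-oxohexanoate | CCC(OC)(OC)C(=O)CC(=O)OC
F4 | step 5 | methyl 2-(2,2-dimethoxybutanoyl)-3-(3,4,5-trimethoxyphenyl)prop-2-enoate (alkene isomers) | CCC(OC)(OC)C(=O)C(=Cc1cc(OC)c(OC)c(OC)c1)C(=O)OC
F5 | step 5 | methyl 2-[(Z)-2-methoxybut-2-enoyl]-3-(3,4,5-trimethoxyphenyl)prop-2-enoate | C/C=C(\OC)C(=O)C(=Cc1cc(OC)c(OC)c(OC)c1)C(=O)OC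
F6 | step 5 | methyl (1S,5R)-3-methoxy-4-methyl-2-oxo-5-(3,4,5-trimethoxyphenyl)cyclopent-3-ene-1-carboxylate | O=C1[C@@H](C(=O)OC)[C@H](c2cc(OC)c(OC)c(OC)c2)C(C)=C1OC
F7 | step 12 | (1R,5S,8R,9R)-5-methoxy-9-methyl-3-(oxiran-2-ylmethyl)-8-(3,4,5-trimethoxyphenyl)-6-oxabicyclo[3.2.2]non-3-ene-2,7-dione (epoxide epimers) | C(C1CO1)C1=C[C@@]2(OC)OC(=O)[C@@H](C1=O)[C@H](c1cc(OC)c(OC)c(OC)c1)[C@H]2C
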